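**Assumption:** Angustone B as drawn has no stereocenter (it is achiral), so no enantiocontrol is needed. The only stereocenter in the route is a transient racemic carbinol in 21, which is destroyed in Step 15.

## Retrosynthetic overview
- The C3–C1′ bond of the isoflavone is disconnected by Suzuki–Miyaura coupling into two similar-sized halves: 3-iodo-5,7-bis(OMOM)-6-prenylchromone (14) and 5-OMOM-2,2-dimethylchromen-6-yl Bpin (24).
- Fragment 14: resorcinol gives 2-prenyl-1,3-bis(MOMO)benzene by directed ortho-metalation (DoM) and alkylation. Ir C–H borylation and oxidation then add the third oxygen, a phloroglucinol pattern. Casiraghi formylation, then MeMgBr and MnO2, gives the 2-hydroxyacetophenone. The pyranone ring is closed last, via an enaminone and I2 iodocyclization.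
- Fragment 24: resorcinol gives 2,6-dihydroxyacetophenone. Symmetry-defined bromination and a Kabbe chromanone synthesis, followed by reduction and dehydration, close the dimethylpyran ring before coupling. Miyaura borylation then installs the boron.
- Ring order: pyranone of the chromone (Step 9); 2,2-dimethylpyran of the B ring (Steps 13–15); then the C3–C1′ coupling (Step 18); finally global MOM removal (Step 19).

## Route

**Step 1**
Reactants: 1 resorcinol
Product: 2 1,3-bis(methoxymethoxy)benzene
Conditions: NaH, MOMCl, THF/DMF, 0 °C → rt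
Reagents that add atoms: MOMCl, ClCOC
Why: Double Williamson-type O-alkylation protects both phenols as MOM ethers, which also serve as strong directing groups for DoM.

**Step 2**
Reactants: 2; 3 prenyl bromide (CC(C)=CCBr)
Product: 4 2-prenyl-1,3-bis(MOMO)benzene
Conditions: n-BuLi, THF, 0 °C; then CuI (10 mol%), 3, −78 °C → rt
Reagents that add atoms: none beyond 3
Why: Directed ortho-metalation occurs exclusively at C2, between the two OMOM groups; Cu-catalysed SN2 alkylation gives the linear prenyl group, placing prenyl where the natural product's C6 sits.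

**Step 3**
Reactants: 4
Product: 5 aryl-Bpin (Bpin at C5)
Conditions: [Ir(cod)OMe]2 (1.5 mol%), dtbpy (3 mol%), B2pin2, THF, 80 °C
Reagents that add atoms: B2pin2, CC1(C)OB(OC1(C)C)B1OC(C)(C)C(C)(C)O1
Why: Ir-catalysed C–H borylation is governed by sterics, so only C5 (meta to all substituents) reacts; this is the route to the third ring oxygen.

**Step 4**
Reactants: 5
Product: 6 4-prenyl-3,5-bis(MOMO)phenol
Conditions: 30% aq. H2O2, NaOH, THF, 0 °C → rt
Reagents that add atoms: H2O2, OO
Why: Oxidative C–B to C–O conversion (boronate oxidation) under basic, non-acidic conditions leaves the MOM ethers and the alkene intact.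

**Step 5**
Reactants: 6; 7 formaldehyde (as paraformaldehyde, C=O)
Product: 8 2-hydroxy-4,6-bis(MOMO)-5-prenylbenzaldehyde
Conditions: MgCl2, Et3N, (CH2O)n, THF, reflux
Reagents that add atoms: none beyond 7
Why: Mg-phenoxide-templated ortho-formylation (Casiraghi) is single-regioisomer because the two ortho positions of 6 are equivalent by symmetry.

**Step 6**
Reactants: 8; 9 methylmagnesium bromide (C[Mg]Br)
Product: 10 1-[2-hydroxy-4,6-bis(MOMO)-5-prenylphenyl]ethanol
Conditions: 9 (3 equiv), THF, 0 °C → rt; NH4Cl work-up
Reagents that add atoms: none beyond 9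
Why: Grignard addition to the aldehyde (the first equivalent deprotonates the phenol) converts the formyl group into the methyl carbinol.

**Step 7**
Reactants: 10
Product: 11 2′-hydroxy-4′,6′-bis(MOMO)-5′-prenylacetophenone
Conditions: activated MnO2, CH2Cl2, rt
Reagents that add atoms: none
Why: MnO2 selectively oxidises the o-hydroxybenzylic alcohol, leaving the prenyl alkene and MOM groups untouched.

**Step 8**
Reactants: 11; 12 DMF dimethyl acetal (CN(C)C(OC)OC)
Product: 13 (E)-enaminone, 3-(dimethylamino)-1-aryl-prop-2-en-1-one
Conditions: 12, toluene, 100 °C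
Reagents that add atoms: none beyond 12
Why: Condensation of the acetyl methyl group with the amide acetal (enaminone formation); the H-bonded phenol is not methylated.

**Step 9**
Reactants: 13
Product: 14 3-iodo-5,7-bis(MOMO)-6-prenylchromone
Conditions: I2, CHCl3, rt
Reagents that add atoms: I2, II
Why: Electrophilic α-iodination of the enaminone followed by phenol conjugate addition and loss of Me2NH closes the pyranone ring (iodocyclization). Closure is only possible through the free OH remote from the prenyl group, giving the 5,7-bis(OMOM)-6-prenyl pattern.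

**Step 10**
Reactants: 2; 15 N-methoxy-N-methylacetamide (CC(=O)N(C)OC)
Product: 16 2,6-bis(MOMO)acetophenone
Conditions: n-BuLi, THF, 0 °C; then 15, −78 °C → rt
Reagents that add atoms: none beyond 15
Why: DoM at C2 followed by Weinreb acylation stops at the ketone stage.

**Step 11**
Reactants: 16
Product: 17 2,6-dihydroxyacetophenone
Conditions: 3 M HCl, MeOH, 50 °C
Reagents that add atoms: none
Why: Aryl MOM ethers ortho to a carbonyl are readily hydrolysed under acid.

**Step 12**
Reactants: 17
Product: 18 3-bromo-2,6-dihydroxyacetophenone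
Conditions: NBS (1.0 equiv), CH2Cl2, −10 °C → rt
Reagents that add atoms: NBS, O=C1CCC(=O)N1Br
Why: Electrophilic bromination at C3 (ortho/para to both OH groups) gives one regioisomer because C3 and C5 are equivalent by symmetry.

**Step 13**
Reactants: 18; 19 acetone (CC(C)=O)
Product: 20 6-bromo-5-hydroxy-2,2-dimethylchroman-4-one
Conditions: 19, pyrrolidine (0.5 equiv), toluene, 4 Å MS, reflux
Reagents that add atoms: none beyond 19
Why: Kabbe condensation followed by intramolecular oxa-Michael addition; ring closure onto the OH para to Br is favoured because closure onto the OH next to Br would put the gem-dimethyl group against Br.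

**Step 14**
Reactants: 20
Product: 21 6-bromo-2,2-dimethylchroman-4,5-diol (racemic)
Conditions: NaBH4, EtOH, 0 °C → rt
Reagents that add atoms: none
Why: Hydride reduction of the ketone; the new carbinol stereocenter is irrelevant because it is removed in the next step.

**Step 15**
Reactants: 21
Product: 22 6-bromo-2,2-dimethyl-2H-chromen-5-ol
Conditions: TsOH·H2O (cat.), toluene, reflux (Dean–Stark)
Reagents that add atoms: none
Why: Acid-catalysed benzylic dehydration gives the conjugated 2,2-dimethylchromene, which is the achiral target B-ring unit.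

**Step 16**
Reactants: 22
Product: 23 6-bromo-5-(MOMO)-2,2-dimethyl-2H-chromene
Conditions: MOMCl, iPr2NEt, CH2Cl2, 0 °C → rt
Reagents that add atoms: MOMCl, ClCOC
Why: Phenol O-alkylation protects the 2′-OH so the boronate and Suzuki steps are clean.

**Step 17**
Reactants: 23
Product: 24 5-(MOMO)-2,2-dimethyl-2H-chromen-6-yl Bpin
Conditions: B2pin2, PdCl2(dppf) (5 mol%), KOAc, dioxane, 90 °C
Reagents that add atoms: B2pin2, CC1(C)OB(OC1(C)C)B1OC(C)(C)C(C)(C)O1
Why: Miyaura borylation converts the aryl bromide to the Bpin coupling partner under basic conditions that the chromene and MOM ether tolerate.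

**Step 18**
Reactants: 14; 24
Product: 25 5,7,2′-tris(MOMO)-6-prenyl-2″,2″-dimethylpyrano[3′,4′]isoflavone (protected angustone B)
Conditions: Pd(PPh3)4 (5 mol%), Na2CO3, DME/H2O 4:1, 80 °C
Reagents that add atoms: none
Why: Suzuki–Miyaura coupling of the 3-iodochromone with the aryl boronate joins the two halves and forms the isoflavone C3–C1′ bond.

**Step 19**
Reactants: 25
Product: 26 Angustone B
Conditions: 3 M HCl, MeOH/THF 1:1, 45 °C
Reagents that add atoms: none
Why: Acid-mediated cleavage of all three MOM acetals; the chelated 5-OMOM goes first, and mild temperature preserves the prenyl and chromene alkenes.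

## Compound list
1 | resorcinol | Oc1cccc(O)c1 | starting material
2 | 1,3-bis(methoxymethoxy)benzene | COCOc1cccc(OCOC)c1 | intermediate
3 | prenyl bromide | CC(C)=CCBr | starting material
4 | 2-prenyl-1,3-bis(MOMO)benzene | COCOc1cccc(OCOC)c1CC=C(C)C | intermediate
5 | 5-Bpin derivative of 4 | COCOc1cc(B2OC(C)(C)C(C)(C)O2)cc(OCOC)c1CC=C(C)C | intermediate
6 | 4-prenyl-3,5-bis(MOMO)phenol | COCOc1cc(O)cc(OCOC)c1CC=C(C)C | intermediate
7 | formaldehyde (paraformaldehyde) | C=O | starting material
8 | 2-hydroxy-4,6-bis(MOMO)-5-prenylbenzaldehyde | O=Cc1c(O)cc(OCOC)c(CC=C(C)C)c1OCOC | intermediate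
9 | methylmagnesium bromide | C[Mg]Br | starting material
10 | 1-aryl-ethanol (secondary carbinol) | CC(O)c1c(O)cc(OCOC)c(CC=C(C)C)c1OCOC | intermediate
11 | 2′-hydroxy-4′,6′-bis(MOMO)-5′-prenylacetophenone | CC(=O)c1c(O)cc(OCOC)c(CC=C(C)C)c1OCOC | intermediate
12 | DMF dimethyl acetal | CN(C)C(OC)OC | starting material
13 | enaminone | CN(C)/C=C/C(=O)c1c(O)cc(OCOC)c(CC=C(C)C)c1OCOC | intermediate
14 | 3-iodo-5,7-bis(MOMO)-6-prenylchromone | O=c1c(I)coc2cc(OCOC)c(CC=C(C)C)c(OCOC)c12 | intermediate
15 | N-methoxy-N-methylacetamide | CC(=O)N(C)OC | starting material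
16 | 2,6-bis(MOMO)acetophenone | CC(=O)c1c(OCOC)cccc1OCOC | intermediate
17 | 2,6-dihydroxyacetophenone | CC(=O)c1c(O)cccc1O | intermediate
18 | 3-bromo-2,6-dihydroxyacetophenone | CC(=O)c1c(O)c(Br)ccc1O | intermediate
19 | acetone | CC(C)=O | starting material
20 | 6-bromo-5-hydroxy-2,2-dimethylchroman-4-one | O=C1CC(C)(C)Oc2ccc(Br)c(O)c12 | intermediate
21 | 6-bromo-2,2-dimethylchroman-4,5-diol (racemic) | OC1CC(C)(C)Oc2ccc(Br)c(O)c12 | intermediate
22 | 6-bromo-2,2-dimethyl-2H-chromen-5-ol | CC1(C)C=Cc2c(O)c(Br)ccc2O1 | intermediate
23 | 6-bromo-5-(MOMO)-2,2-dimethyl-2H-chromene | CC1(C)C=Cc2c(OCOC)c(Br)ccc2O1 | intermediate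
24 | 5-(MOMO)-2,2-dimethyl-2H-chromen-6-yl Bpin | CC1(C)C=Cc2c(OCOC)c(B3OC(C)(C)C(C)(C)O3)ccc2O1 | intermediate
25 | tris-MOM-protected angustone B | O=c1c(-c2ccc3OC(C)(C)C=Cc3c2OCOC)coc2cc(OCOC)c(CC=C(C)C)c(OCOC)c12 | intermediate
26 | Angustone B | CC(C)=CCc1c(O)cc2occ(-c3ccc4OC(C)(C)C=Cc4c3O)c(=O)c2c1O | target

## Step count
- Total steps: 19.
- Longest linear sequence: 11 (Steps 1–9, 18, 19; the B-ring branch Steps 1, 10–17, 18, 19 is also 11).

## Three steps most likely to fail
1. **Step 19, global MOM removal.** The prenyl and 2,2-dimethylchromene units may cyclise or hydrate under aqueous acid.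
   Fallback: redo the route with Pd(0)-labile allyl-type protecting groups on the oxygens instead of MOM, removed at the end with Pd(PPh3)4/K2CO3/MeOH under neutral conditions.
2. **Step 13, Kabbe closure regiochemistry.** Closure onto the OH next to Br would give the wrong 8-bromo chromanone.
   Fallback: build 5-hydroxy-2,2-dimethylchromene from symmetric 2-prenylresorcinol (from 4, then deprotection and oxidative cyclisation). Then install boron at C6 by MOM-directed lithiation/borylation of the 5-OMOM ether, so the Br blocking strategy is avoided entirely.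
3. **Step 3, Ir borylation of the prenylated arene.** The trisubstituted alkene may compete, or conversion may be low.
   Fallback: reorder the A-ring synthesis. Borylate and oxidise compound 2 first to give 3,5-bis(MOMO)phenol, protect the phenol as a TIPS ether, and prenylate between the two OMOM groups by DoM. Then remove TIPS with fluoride and continue from Step 5.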